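**Plan**
Ring labels: A and D are the two 3-hydroxyphenyl rings, B is the para-phenylene ring, C is the 1,2,4-trisubstituted phenol ring (chain at C1, aryloxy at C3, OH at C4).
Enabling feature: the benzylic CH2 on C1 of ring C and the benzylic CH2 on C1 of ring B, each para to an oxygen of the B–O–C core, are both bonded to the CH2 of the same 3-hydroxybenzyl unit. The target is therefore one dialdehyde core plus two copies of one benzyl nucleophile.
Retrosynthesis: both ArCH2–CH2Ar bonds are cut together (as C=C, with the three OH groups masked as benzyl ethers), then the ring B C–O bond of the diaryl ether is cut.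
Forward: an SNAr reaction assembles the B–O–C dialdehyde; one twofold Horner–Wadsworth–Emmons reaction attaches rings D and A to the two formyl carbons (three components, one operation); one hydrogenation saturates both alkenes and frees all three phenols.
Stereochemistry: the target has no stereocentre; the transient E alkenes are erased by the hydrogenation.

Key step: step 3

Remark: 4-(benzyloxy)-3-hydroxybenzaldehyde (the 4-O-monobenzyl ether of protocatechualdehyde) and 3-(benzyloxy)benzyl bromide are taken as purchasable building blocks.

**Step 1**
Reactants: 1 4-(benzyloxy)-3-hydroxybenzaldehyde; 2 4-fluorobenzaldehyde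
Product: 4 4-(benzyloxy)-3-(4-formylphenoxy)benzaldehyde, via potassium phenoxide 3 (not isolated)
Conditions: K2CO3 (2 equiv), DMF, 120 °C, N2
Reagents that add atoms: none
Why: Nucleophilic aromatic substitution (SNAr), in which the phenoxide of 1 attacks the fluoroarene 2 activated by its para-formyl group and fluoride leaves, while the benzyl ether and the two non-enolisable aldehydes should tolerate carbonate in DMF.

**Step 2**
Reactants: 5 3-(benzyloxy)benzyl bromide
Product: 6 diethyl [3-(benzyloxy)benzyl]phosphonate
Conditions: P(OEt)3 (1.5 equiv), neat, 140 °C, bromoethane distilled off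
Reagents that add atoms: triethyl phosphite, CCOP(OCC)OCC
Why: Michaelis–Arbuzov reaction, in which phosphorus displaces the benzylic bromide by SN2 and bromide dealkylates the resulting alkoxyphosphonium ion.

**Step 3**
Reactants: 4 4-(benzyloxy)-3-(4-formylphenoxy)benzaldehyde; 6 diethyl [3-(benzyloxy)benzyl]phosphonate (2.3 equiv)
Product: 9 (E,E)-bis-stilbene tris(benzyl ether), via potassium phosphonate carbanion 7 (not isolated), via mono-stilbene aldehyde 8 (not isolated)
Conditions: 6, KOtBu (2.5 equiv), THF, 0 °C; then 4, 0 °C → rt
Reagents that add atoms: none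
Why: Twofold Horner–Wadsworth–Emmons olefination: the benzylic phosphonate carbanion 7 adds to each formyl carbon of 4, the oxyanion closes to an oxaphosphetane, and syn-elimination of diethyl phosphate gives the alkene, so the ring C–CH=CH–ring D and ring B–CH=CH–ring A bonds form in one operation from three components. The closest known reaction type is the stilbene-forming HWE reaction of benzylphosphonates with aromatic aldehydes, including twofold versions on aromatic dialdehydes. No ring is closed and no stereocentre is created; the E geometry expected from reversible addition is irrelevant because both alkenes are hydrogenated in step 4. The step needs complete reaction at both aldehydes without side reactions: neither aldehyde is enolisable, the benzyl ethers and the diaryl ether are inert to KOtBu, and the excess of 7 should carry the less electrophilic para-alkoxy aldehyde of ring C to completion after the ring B aldehyde has reacted; since the same benzyl unit goes to both ends, no site selectivity between the formyl groups is required.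

**Step 4**
Reactants: 9 (E,E)-bis-stilbene tris(benzyl ether)
Product: 11 perrottetin E, via tri-O-benzylperrottetin E 10 (not isolated)
Conditions: H2 (1–3 bar), 10% Pd/C, THF–MeOH (1:1), rt
Reagents that add atoms: none
Why: Heterogeneous catalytic hydrogenation should saturate both stilbene C=C bonds and then hydrogenolyse the three benzylic C–O bonds of the benzyl ethers in the same operation, while the diaryl ether and the arene rings are inert under these mild conditions.

**Compound list**
1 | 4-(benzyloxy)-3-hydroxybenzaldehyde | O=Cc1ccc(OCc2ccccc2)c(O)c1 | starting material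
2 | 4-fluorobenzaldehyde | O=Cc1ccc(F)cc1 | starting material
3 | potassium 2-(benzyloxy)-5-formylphenolate (phenoxide of 1) | [K+].[O-]c1cc(C=O)ccc1OCc1ccccc1 | intermediate (not isolated)
4 | 4-(benzyloxy)-3-(4-formylphenoxy)benzaldehyde | O=Cc1ccc(Oc2cc(C=O)ccc2OCc2ccccc2)cc1 | intermediate
5 | 3-(benzyloxy)benzyl bromide, i.e. 1-(benzyloxy)-3-(bromomethyl)benzene | BrCc1cccc(OCc2ccccc2)c1 | starting material
6 | diethyl [3-(benzyloxy)benzyl]phosphonate | CCOP(=O)(OCC)Cc1cccc(OCc2ccccc2)c1 | intermediate
7 | potassium salt of the benzylic carbanion of 6 | CCOP(=O)(OCC)[CH-]c1cccc(OCc2ccccc2)c1.[K+] | intermediate (not isolated)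
8 | 4-(benzyloxy)-3-{4-[(E)-2-[3-(benzyloxy)phenyl]ethenyl]phenoxy}benzaldehyde (first olefination expected at the more electrophilic ring B aldehyde; the regioisomer would converge on 9) | O=Cc1ccc(OCc2ccccc2)c(Oc2ccc(/C=C/c3cccc(OCc4ccccc4)c3)cc2)c1 | intermediate (not isolated)
9 | 1-(benzyloxy)-4-[(E)-2-[3-(benzyloxy)phenyl]ethenyl]-2-{4-[(E)-2-[3-(benzyloxy)phenyl]ethenyl]phenoxy}benzene | c1ccccc1COc1cccc(/C=C/c2ccc(Oc3cc(/C=C/c4cccc(OCc5ccccc5)c4)ccc3OCc3ccccc3)cc2)c1 | intermediate
10 | tri-O-benzylperrottetin E, i.e. 1-(benzyloxy)-4-{2-[3-(benzyloxy)phenyl]ethyl}-2-(4-{2-[3-(benzyloxy)phenyl]ethyl}phenoxy)benzene | c1ccccc1COc1cccc(CCc2ccc(Oc3cc(CCc4cccc(OCc5ccccc5)c4)ccc3OCc3ccccc3)cc2)c1 | intermediate (not isolated)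
11 | perrottetin E, i.e. 4-[2-(3-hydroxyphenyl)ethyl]-2-{4-[2-(3-hydroxyphenyl)ethyl]phenoxy}phenol | Oc1cccc(CCc2ccc(Oc3cc(CCc4cccc(O)c4)ccc3O)cc2)c1 | target

**Step count**
Total steps: 4. Longest linear sequence: 3 steps (1 → 3 → 4, or 2 → 3 → 4).

**Steps most likely to fail**

Step 3. The second olefination may stall at the electron-rich para-alkoxy aldehyde of ring C, or the dialdehyde may be eroded by base before both ends have reacted. The fallback reverses the polarity of the coupling, sets out from 4 and comes back at 9. NaBH4 (MeOH–THF, 0 °C) should reduce 4 to the diol [4-(benzyloxy)-3-[4-(hydroxymethyl)phenoxy]phenyl]methanol F1. PBr3 (CH2Cl2, 0 °C) should convert this into 1-(benzyloxy)-4-(bromomethyl)-2-[4-(bromomethyl)phenoxy]benzene F2, used crude. Arbuzov reaction with triethyl phosphite (neat, 130 °C) should give the tetraethyl bis-phosphonate F3. A twofold HWE reaction of F3 with commercial 3-(benzyloxy)benzaldehyde (2.3 equiv; KOtBu, THF, 0 °C → rt), now a more electrophilic meta-alkoxy aldehyde, should form the same two alkenes and return to 9.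

Step 4. The hydrogenolysis may stall at partly benzylated stages through catalyst poisoning or poor solubility of 9, and forcing conditions could begin to saturate arene rings. The fallback uses no metal catalyst for the C–O cleavage, sets out from 9 and comes back at 11. Diimide reduction (TsNHNH2, NaOAc, THF–H2O, reflux) should saturate only the two alkenes to give 10, here isolated. BCl3 with pentamethylbenzene as cation scavenger (CH2Cl2, −78 °C) should then cleave the three aryl benzyl ethers to give 11. This fallback makes no compound outside the list (F0).

Step 1. Substitution at the only moderately activated fluoroarene may be slow, and prolonged heating may cause loss of the benzyl ether or degradation of the aldehydes. The fallback forms the diaryl ether by oxidative copper-mediated C–O coupling at room temperature, sets out from 1 and comes back at 4. It is a Chan–Lam coupling of 1 with commercial 4-formylphenylboronic acid (Cu(OAc)2, pyridine, 4 Å molecular sieves, CH2Cl2, air, rt). This fallback makes no compound outside the list (F0).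

**Further compounds**
F1 | step 3 | [4-(benzyloxy)-3-[4-(hydroxymethyl)phenoxy]phenyl]methanol | OCc1ccc(Oc2cc(CO)ccc2OCc2ccccc2)cc1
F2 | step 3 | 1-(benzyloxy)-4-(bromomethyl)-2-[4-(bromomethyl)phenoxy]benzene | BrCc1ccc(Oc2cc(CBr)ccc2OCc2ccccc2)cc1
F3 | step 3 | tetraethyl bis-phosphonate: diethyl {4-[2-(benzyloxy)-5-[(diethoxyphosphoryl)methyl]phenoxy]benzyl}phosphonate | CCOP(=O)(OCC)Cc1ccc(Oc2cc(CP(=O)(OCC)OCC)ccc2OCc2ccccc2)cc1
F0 | step 4 | none | none
F0 | step 1 | none | none
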